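**Plan**

Numbering: core C1–C8a (ring A is the benzene ring, ring B the dihydro ring), pyrone ring C O1'–C6'.
Cuts: the end game only unmasks (two aryl O–Me, two ester O–Me) and raises the C6' substituent from CH2OSi to CO2H; before that, ring C is cut at C4'–C5' and O1'–C6', the alkynoic acid at C2'–C3' (CO2), ring B at C4–C4a, C3–C4 and C2–C3, and C1 from its alkyne.
Enabling feature: ring C (O1', C2'=O, C3'H, C4' on C1, C5'H, C6' bearing the carboxyl) is the cyclised form of an alkynoic ester of an enol. C2'–C3'≡C4' is a prop-2-ynoate with C4' bound to C1, and O1'–C6'(=C5'H2) is a 1-substituted vinyl ester, so joining the enol methylene C5' to C4' closes the ring. C6' is carried as CH2OSi through this closure so that the enol alkene stays nucleophilic.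
Forward order: arylidene Meldrum's acid from veratraldehyde; conjugate alkynylation (C1–alkyne); bromoacetate alkylation (C2–C3) and methanolysis/decarboxylation; formylation (C3–C4) and Friedel–Crafts cyclodehydration closing ring B para to a methoxy group of ring A; alkyne carboxylation; gold-catalysed coupling with a propargyl silyl ether closing ring C; oxidation at C6'; global deprotection.
Stereochemistry: C1 comes from the rhodium-catalysed enantioselective conjugate alkynylation (ligand control). C2 is set by base equilibration to the trans isomer relative to C1 (thermodynamic control). No basic step follows the alkynoic acid, because C1–H lies γ to the alkynoate and later to the pyrone carbonyl.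

Key step: step 8

Assumption: the (R)-configured bisphosphine is taken to give the S adduct in step 2; if the sense of induction is the opposite, the (S)-ligand is used and nothing else changes.

**Route**

Step 1
Reactants: 1 3,4-dimethoxybenzaldehyde; 2 Meldrum's acid (2,2-dimethyl-1,3-dioxane-4,6-dione)
Product: 3 5-(3,4-dimethoxybenzylidene)-2,2-dimethyl-1,3-dioxane-4,6-dione
Conditions: H2O, 75 °C
Reagents that add atoms: none
Why: Knoevenagel condensation of an aromatic aldehyde with the highly acidic Meldrum's acid proceeds without catalyst in hot water, and the arylidene product should crystallise from the medium.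

Step 2
Reactants: 3 5-(3,4-dimethoxybenzylidene)-2,2-dimethyl-1,3-dioxane-4,6-dione; 4 ethynyltrimethylsilane
Product: 5 5-[(1S)-1-(3,4-dimethoxyphenyl)-3-(trimethylsilyl)prop-2-yn-1-yl]-2,2-dimethyl-1,3-dioxane-4,6-dione
Conditions: [Rh(OAc)(C2H4)2]2 (2.5 mol%), (R)-3,5-xylyl-MeO-BIPHEP (5.5 mol%), 4 (excess), 1,4-dioxane/H2O, 12 °C
Reagents that add atoms: none
Why: Rhodium-catalysed enantioselective conjugate alkynylation is established for 5-benzylidene Meldrum's acids and silylacetylenes; an alkynyl complex of monovalent rhodium adds 1,4 to the doubly activated alkene, and the chiral bisphosphine selects the face of the arylidene that gives the S adduct, which fixes C1 of the target.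

Step 3
Reactants: 5 5-[(1S)-1-(3,4-dimethoxyphenyl)-3-(trimethylsilyl)prop-2-yn-1-yl]-2,2-dimethyl-1,3-dioxane-4,6-dione; 6 methyl bromoacetate
Product: 7 methyl 2-{5-[(1R)-1-(3,4-dimethoxyphenyl)-3-(trimethylsilyl)prop-2-yn-1-yl]-2,2-dimethyl-4,6-dioxo-1,3-dioxan-5-yl}acetate
Conditions: K2CO3, DMF, rt
Reagents that add atoms: none
Why: SN2 C-alkylation of the stabilised Meldrum's acid anion by a reactive α-halo ester makes C5 quaternary and achiral, and the mild carbonate base leaves the silylalkyne and C1 untouched (the descriptor at C1 changes by priority only).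

Step 4
Reactants: 7 methyl 2-{5-[(1R)-1-(3,4-dimethoxyphenyl)-3-(trimethylsilyl)prop-2-yn-1-yl]-2,2-dimethyl-4,6-dioxo-1,3-dioxan-5-yl}acetate
Product: 9 dimethyl 2-[(1R)-1-(3,4-dimethoxyphenyl)prop-2-yn-1-yl]butanedioate (both C2 epimers), via malonic half-acid 8 (not isolated)
Conditions: NaOMe (2.5 equiv), MeOH, 0 °C → rt; aq. HCl; then DMSO, 110 °C
Reagents that add atoms: NaOMe, [Na+].[O-]C
Why: Methoxide opens the cyclic acylal by acyl substitution with loss of acetone (Meldrum's acid methanolysis) and removes the alkynyl silyl group, and the malonic half-acid then decarboxylates on heating; C2 forms without control here and is corrected in step 6.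

Step 5
Reactants: 9 dimethyl 2-[(1R)-1-(3,4-dimethoxyphenyl)prop-2-yn-1-yl]butanedioate
Product: 10 dimethyl 2-[(1R)-1-(3,4-dimethoxyphenyl)prop-2-yn-1-yl]-3-(hydroxymethylidene)butanedioate (enol form of the 3-formylsuccinate; C2 epimers)
Conditions: HCO2Me, TiCl4, Et3N, CH2Cl2, 0 °C
Reagents that add atoms: methyl formate, COC=O
Why: In this titanium-mediated crossed Claisen condensation (soft enolisation) the unhindered succinate methylene is enolised in preference to the branched C2–H and formylated by methyl formate; only this regioisomer can rest as the chelated enolate of a β-formyl ester, and the amine base is too weak to reach the benzylic propargylic C1–H.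

Step 6
Reactants: 10 dimethyl 2-[(1R)-1-(3,4-dimethoxyphenyl)prop-2-yn-1-yl]-3-(hydroxymethylidene)butanedioate
Product: 12 dimethyl (1R,2S)-1-ethynyl-6,7-dimethoxy-1,2-dihydronaphthalene-2,3-dicarboxylate, via cis/trans diester mixture 11 (not isolated)
Conditions: MeSO3H, CH2Cl2, 0 °C → rt; aq. NaHCO3 work-up; then NaOMe (0.3 equiv), MeOH, rt
Reagents that add atoms: none
Why: Acid activates the formyl group for an intramolecular Friedel–Crafts hydroxyalkylation at the ring carbon para to a methoxy group (six-membered ring B), and the benzylic alcohol dehydrates through a p-methoxybenzyl cation to the C3=C4 alkene; catalytic methoxide then epimerises C2 by reversible enolisation to the trans isomer, in which the C1 ethynyl and C2 ester groups are both pseudo-axial and strain against the C3 ester is relieved, so C2 is set under thermodynamic control relative to C1, with any residual cis isomer to be separated and resubmitted.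

Step 7
Reactants: 12 dimethyl (1R,2S)-1-ethynyl-6,7-dimethoxy-1,2-dihydronaphthalene-2,3-dicarboxylate
Product: 13 3-[(1R,2S)-2,3-bis(methoxycarbonyl)-6,7-dimethoxy-1,2-dihydronaphthalen-1-yl]prop-2-ynoic acid
Conditions: CuCl (cat.), TMEDA (cat.), K2CO3, CO2 (1 atm), DMF, rt; then cold dilute aq. HCl
Reagents that add atoms: carbon dioxide, O=C=O
Why: In this copper-catalysed C–H carboxylation of a terminal alkyne, carbonate forms the acetylide of monovalent copper, which inserts CO2; under CO2 the medium is too weakly basic to reach C1–H, and any epimerisation at C2 only returns the trans isomer.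

Step 8
Reactants: 13 3-[(1R,2S)-2,3-bis(methoxycarbonyl)-6,7-dimethoxy-1,2-dihydronaphthalen-1-yl]prop-2-ynoic acid; 14 tert-butyldimethyl(prop-2-yn-1-yloxy)silane
Product: 16 dimethyl (1R,2S)-1-[6-({[tert-butyl(dimethyl)silyl]oxy}methyl)-2-oxo-2H-pyran-4-yl]-6,7-dimethoxy-1,2-dihydronaphthalene-2,3-dicarboxylate, via enol ester 15 (not isolated)
Conditions: Ph3PAuNTf2 (5 mol%), 14 (3 equiv), CH2Cl2, rt
Reagents that add atoms: none
Why: Cationic monovalent gold first activates the terminal alkyne of 14 for Markovnikov addition of the carboxylic acid of 13, giving the 1-substituted vinyl ester 15; the same catalyst then binds the alkynoate triple bond, the enol methylene C5' attacks C4' (the alkyne carbon on C1, remote from the carbonyl), and loss of the C5' proton from the oxocarbenium ion followed by protodeauration at C3' gives the aromatic 2-pyrone. The closest known reaction type is the gold-catalysed coupling of propiolic acids with terminal alkynes to 4,6-disubstituted 2-pyrones through vinyl propiolates. Ring C closes in the 6-endo-dig mode. No stereocentre is created, and C1 and C2 are not touched, because the medium is neutral to weakly acidic and C1–H becomes acidified only once the pyrone exists. The step needs Markovnikov O–H addition and 6-endo instead of 5-exo closure; the first follows from the terminal alkyne, the second from the polarisation of the alkynoate, which makes C4' the only electrophilic carbon and leaves the ring alkene without a reachable one. Participation of the C2 ester carbonyl is held back because it is a methyl ester that cannot shed its alkyl group and sits trans-diaxial to the alkyne.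

Step 9
Reactants: 16 dimethyl (1R,2S)-1-[6-({[tert-butyl(dimethyl)silyl]oxy}methyl)-2-oxo-2H-pyran-4-yl]-6,7-dimethoxy-1,2-dihydronaphthalene-2,3-dicarboxylate
Product: 17 dimethyl (1R,2S)-1-[6-(hydroxymethyl)-2-oxo-2H-pyran-4-yl]-6,7-dimethoxy-1,2-dihydronaphthalene-2,3-dicarboxylate
Conditions: HF·pyridine, THF, 0 °C → rt
Reagents that add atoms: none
Why: Fluoride cleavage of a primary silyl ether (desilylation) under buffered acidic conditions spares the esters, the pyrone and the now acidified C1–H.

Step 10
Reactants: 17 dimethyl (1R,2S)-1-[6-(hydroxymethyl)-2-oxo-2H-pyran-4-yl]-6,7-dimethoxy-1,2-dihydronaphthalene-2,3-dicarboxylate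
Product: 18 4-[(1R,2S)-2,3-bis(methoxycarbonyl)-6,7-dimethoxy-1,2-dihydronaphthalen-1-yl]-2-oxo-2H-pyran-6-carboxylic acid
Conditions: TEMPO (20 mol%), PhI(OAc)2 (2.2 equiv), MeCN/H2O (1:1), rt
Reagents that add atoms: water, O
Why: Oxoammonium oxidation (TEMPO with PhI(OAc)2 as terminal oxidant) takes the primary alcohol to the aldehyde, whose hydrate is oxidised on to the acid, under mildly acidic conditions that should leave the electron-rich arene, the ring alkene and both stereocentres alone.

Step 11
Reactants: 18 4-[(1R,2S)-2,3-bis(methoxycarbonyl)-6,7-dimethoxy-1,2-dihydronaphthalen-1-yl]-2-oxo-2H-pyran-6-carboxylic acid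
Product: 20 (1R,2S)-1-(6-carboxy-2-oxo-2H-pyran-4-yl)-6,7-dihydroxy-1,2-dihydronaphthalene-2,3-dicarboxylic acid (CNP0195322.1), via catechol diester 19 (not isolated)
Conditions: BBr3 (excess), CH2Cl2, −78 → 0 °C; H2O; then 6 M aq. HCl/1,4-dioxane (1:1), 80 °C, argon
Reagents that add atoms: water, O
Why: BBr3 cleaves the two aryl methyl ethers by Lewis-acid-assisted SN2 demethylation, and aqueous acid then hydrolyses the two methyl esters (acid-catalysed acyl–oxygen hydrolysis) without any basic stage, so the pyrone ring and C1–H are never exposed to base and any enolisation at C2 returns the favoured trans isomer.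

**Compound list**

1 | 3,4-dimethoxybenzaldehyde | COc1ccc(C=O)cc1OC | starting material
2 | Meldrum's acid (2,2-dimethyl-1,3-dioxane-4,6-dione) | CC1(C)OC(=O)CC(=O)O1 | starting material
3 | 5-(3,4-dimethoxybenzylidene)-2,2-dimethyl-1,3-dioxane-4,6-dione | COc1ccc(C=C2C(=O)OC(C)(C)OC2=O)cc1OC | intermediate
4 | ethynyltrimethylsilane | C#C[Si](C)(C)C | starting material
5 | 5-[(1S)-1-(3,4-dimethoxyphenyl)-3-(trimethylsilyl)prop-2-yn-1-yl]-2,2-dimethyl-1,3-dioxane-4,6-dione | C[Si](C)(C)C#C[C@H](c1ccc(OC)c(OC)c1)C1C(=O)OC(C)(C)OC1=O | intermediate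
6 | methyl bromoacetate | COC(=O)CBr | starting material
7 | methyl 2-{5-[(1R)-1-(3,4-dimethoxyphenyl)-3-(trimethylsilyl)prop-2-yn-1-yl]-2,2-dimethyl-4,6-dioxo-1,3-dioxan-5-yl}acetate | C[Si](C)(C)C#C[C@H](c1ccc(OC)c(OC)c1)C1(CC(=O)OC)C(=O)OC(C)(C)OC1=O | intermediate
8 | (3R)-3-(3,4-dimethoxyphenyl)-2-(methoxycarbonyl)-2-(2-methoxy-2-oxoethyl)pent-4-ynoic acid (both C2 epimers) | C#C[C@H](c1ccc(OC)c(OC)c1)C(CC(=O)OC)(C(=O)OC)C(=O)O | intermediate
9 | dimethyl 2-[(1R)-1-(3,4-dimethoxyphenyl)prop-2-yn-1-yl]butanedioate (both C2 epimers) | C#C[C@H](c1ccc(OC)c(OC)c1)C(CC(=O)OC)C(=O)OC | intermediate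
10 | dimethyl 2-[(1R)-1-(3,4-dimethoxyphenyl)prop-2-yn-1-yl]-3-(hydroxymethylidene)butanedioate (C2 epimers, enol form) | C#C[C@H](c1ccc(OC)c(OC)c1)C(C(=O)OC)C(=CO)C(=O)OC | intermediate
11 | dimethyl (1R)-1-ethynyl-6,7-dimethoxy-1,2-dihydronaphthalene-2,3-dicarboxylate (cis and trans at C2) | COC(=O)C1=Cc2cc(OC)c(OC)cc2[C@@H](C#C)C1C(=O)OC | intermediate
12 | dimethyl (1R,2S)-1-ethynyl-6,7-dimethoxy-1,2-dihydronaphthalene-2,3-dicarboxylate (trans) | COC(=O)C1=Cc2cc(OC)c(OC)cc2[C@@H](C#C)[C@@H]1C(=O)OC | intermediate
13 | 3-[(1R,2S)-2,3-bis(methoxycarbonyl)-6,7-dimethoxy-1,2-dihydronaphthalen-1-yl]prop-2-ynoic acid | COC(=O)C1=Cc2cc(OC)c(OC)cc2[C@@H](C#CC(=O)O)[C@@H]1C(=O)OC | intermediate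
14 | tert-butyldimethyl(prop-2-yn-1-yloxy)silane | C#CCO[Si](C)(C)C(C)(C)C | starting material
15 | 3-{[tert-butyl(dimethyl)silyl]oxy}prop-1-en-2-yl 3-[(1R,2S)-2,3-bis(methoxycarbonyl)-6,7-dimethoxy-1,2-dihydronaphthalen-1-yl]prop-2-ynoate | COC(=O)C1=Cc2cc(OC)c(OC)cc2[C@@H](C#CC(=O)OC(=C)CO[Si](C)(C)C(C)(C)C)[C@@H]1C(=O)OC | intermediate
16 | dimethyl (1R,2S)-1-[6-({[tert-butyl(dimethyl)silyl]oxy}methyl)-2-oxo-2H-pyran-4-yl]-6,7-dimethoxy-1,2-dihydronaphthalene-2,3-dicarboxylate | COC(=O)C1=Cc2cc(OC)c(OC)cc2[C@@H](c2cc(CO[Si](C)(C)C(C)(C)C)oc(=O)c2)[C@@H]1C(=O)OC | intermediate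
17 | dimethyl (1R,2S)-1-[6-(hydroxymethyl)-2-oxo-2H-pyran-4-yl]-6,7-dimethoxy-1,2-dihydronaphthalene-2,3-dicarboxylate | COC(=O)C1=Cc2cc(OC)c(OC)cc2[C@@H](c2cc(CO)oc(=O)c2)[C@@H]1C(=O)OC | intermediate
18 | 4-[(1R,2S)-2,3-bis(methoxycarbonyl)-6,7-dimethoxy-1,2-dihydronaphthalen-1-yl]-2-oxo-2H-pyran-6-carboxylic acid | COC(=O)C1=Cc2cc(OC)c(OC)cc2[C@@H](c2cc(C(=O)O)oc(=O)c2)[C@@H]1C(=O)OC | intermediate
19 | 4-[(1R,2S)-6,7-dihydroxy-2,3-bis(methoxycarbonyl)-1,2-dihydronaphthalen-1-yl]-2-oxo-2H-pyran-6-carboxylic acid | COC(=O)C1=Cc2cc(O)c(O)cc2[C@@H](c2cc(C(=O)O)oc(=O)c2)[C@@H]1C(=O)OC | intermediate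
20 | (1R,2S)-1-(6-carboxy-2-oxo-2H-pyran-4-yl)-6,7-dihydroxy-1,2-dihydronaphthalene-2,3-dicarboxylic acid (CNP0195322.1) | O=C(O)C1=Cc2cc(O)c(O)cc2[C@@H](c2cc(C(=O)O)oc(=O)c2)[C@@H]1C(=O)O | target

**Count and risks**

Total step count: 11. Longest linear sequence: 11 steps (from 1; the route is fully linear).

Steps most likely to fail:

Step 8. The intermolecular O–H addition may be outrun by protodecarboxylation of the alkynoic acid or by hydration and oligomerisation of the terminal alkyne, and the 6-endo attack may be slow at the hindered alkyne carbon C4'. The fallback closes ring C at O1'–C6' instead and sets out from 13. Hydroiodination with NaI in acetic acid at 70 °C should add HI anti across the alkynoic acid and give the (Z)-3-iodopropenoic acid F1. Negishi coupling of this with [3-(tert-butyldimethylsilyloxy)prop-1-ynyl]zinc bromide (from 14, n-BuLi, then ZnBr2; in excess, since the first equivalent is taken by the acid) under Pd(PPh3)4 catalysis should give, with retention of alkene geometry, the (Z)-2-en-4-ynoic acid F2. ZnBr2-catalysed 6-endo-dig lactonisation of the carboxyl group onto the alkyne then returns to the route at 16.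

Step 6. The acid may hydrate or oligomerise the terminal alkyne faster than the ring closes, the enolised formyl group may resist ionisation, or the enolate in the equilibration may reprotonate at C4 and move the double bond out of conjugation with ring A. The fallback puts the one-carbon unit on the arene instead of the succinate and sets out from 9, leaving out step 5. Rieche formylation (Cl2CHOMe, TiCl4, CH2Cl2, −78 → 0 °C) at the ring position para to a methoxy group and ortho to the side chain should give the aryl aldehyde F3. NaOMe in MeOH then effects intramolecular aldol condensation of the succinate methylene onto the aldehyde with dehydration, together with equilibration at C2, and returns to the route at 12.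

Step 2. Facial selectivity may be insufficient, or conjugate addition slow, with the electron-rich arylidene. The fallback replaces asymmetric catalysis by resolution and sets out from 3. Uncatalysed 1,4-addition of [(trimethylsilyl)ethynyl]magnesium bromide (THF, −20 °C) gives the racemic adduct F4. Because the monosubstituted Meldrum's acid is a strong carbon acid, it forms diastereomeric salts with one enantiomer of 1-phenylethylamine, and crystallisation should give the 1-phenylethylammonium salt F5 of the S acid (the amine enantiomer is chosen so that this pairing is the less soluble one). Dilute aqueous HCl liberates the acid and returns to the route at 5.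

Further compounds
F1 | step 8 | (2Z)-3-[2,3-bis(methoxycarbonyl)-6,7-dimethoxy-1,2-dihydronaphthalen-1-yl]-3-iodoprop-2-enoic acid, C1 and C2 trans with the spatial arrangement of 13 | COC(=O)C1=Cc2cc(OC)c(OC)cc2[C@@H](/C(I)=C/C(=O)O)[C@@H]1C(=O)OC
F2 | step 8 | (2Z)-3-[2,3-bis(methoxycarbonyl)-6,7-dimethoxy-1,2-dihydronaphthalen-1-yl]-6-{[tert-butyl(dimethyl)silyl]oxy}hex-2-en-4-ynoic acid, C1 and C2 trans with the spatial arrangement of 13 | COC(=O)C1=Cc2cc(OC)c(OC)cc2[C@@H](/C(C#CCO[Si](C)(C)C(C)(C)C)=C/C(=O)O)[C@@H]1C(=O)OC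
F3 | step 6 | dimethyl 2-[(1R)-1-(2-formyl-4,5-dimethoxyphenyl)prop-2-yn-1-yl]butanedioate (both C2 epimers) | C#C[C@H](c1cc(OC)c(OC)cc1C=O)C(CC(=O)OC)C(=O)OC
F4 | step 2 | racemic 5-[1-(3,4-dimethoxyphenyl)-3-(trimethylsilyl)prop-2-yn-1-yl]-2,2-dimethyl-1,3-dioxane-4,6-dione | C[Si](C)(C)C#CC(c1ccc(OC)c(OC)c1)C1C(=O)OC(C)(C)OC1=O
F5 | step 2 | 1-phenylethylammonium salt of 5-[(1S)-1-(3,4-dimethoxyphenyl)-3-(trimethylsilyl)prop-2-yn-1-yl]-2,2-dimethyl-1,3-dioxane-4,6-dione (single diastereomer; cation drawn without its configuration) | CC([NH3+])c1ccccc1.C[Si](C)(C)C#C[C@H](c1ccc(OC)c(OC)c1)C1=C([O-])OC(C)(C)OC1=O
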